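**Plan**
1. Retrosynthesis: four benzyl ethers are stripped, then ring C is cut at O1–C2 and at C4–C4a together. This leaves a 2-benzylated phloroglucinol (ring A with the C8 4-oxybenzyl group) and a trans-(2R,3S)-3-arylglycidic acid (C4–C3–C2 with ring B). The CH2–aryl bond at C8 goes back to an aldehyde and an aryl Grignard reagent.
2. Enabling feature: O1 and C4a are ortho neighbours on ring A and act as an O,C-1,3-dinucleophile. C4 (acyl) and C2 (benzylic, activated by the para oxygen of ring B) are 1,3-related electrophiles on either side of carbinol C3, so C2–C3–C4 is an epoxy acid in disguise.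
3. The halves are tied as the aryl ester through the future O1, with iodine on the future C4a. Iodine–lithium exchange moves the acyl group from O1 to C4a, and the oxygen so unmasked opens the epoxide at C2. Tether, iodine and oxirane all disappear in that step.
4. Forward order: rings A, B and the benzyl ring are bought. The temporary oxirane arises in step 6, the fragments are joined in step 9, ring C closes in step 10, and hydrogenolysis ends the route.
5. Stereochemistry: both centres come from one catalytic asymmetric epoxidation. C3 keeps its C–O bond (R) and C2 is inverted by O1 (S to R), which gives the 2,3-trans (2R,3R) compound.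

Key step: step 10

Assumption: 4-(benzyloxy)phenylmagnesium bromide (THF solution), (triphenylphosphoranylidene)acetaldehyde and the (R)-diarylprolinol silyl ether of step 6 are taken as commercial.

**Step 1**
Reactants: 1 2,4,6-trihydroxybenzaldehyde
Product: 2 2,4-bis(benzyloxy)-6-hydroxybenzaldehyde
Conditions: BnBr (2.05 equiv), K2CO3 (2.1 equiv), DMF, rt
Reagents that add atoms: benzyl bromide, BrCc1ccccc1
Why: Williamson ether synthesis with two equivalents of benzyl bromide should spare one ortho hydroxyl, because this one is tied to the formyl oxygen by a hydrogen bond and is the least nucleophilic of the three.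

**Step 2**
Reactants: 2 2,4-bis(benzyloxy)-6-hydroxybenzaldehyde
Product: 3 4,6-bis(benzyloxy)-2-hydroxy-3-iodobenzaldehyde
Conditions: NIS (1.05 equiv), MeCN–CH2Cl2, 0 °C to rt, dark
Reagents that add atoms: N-iodosuccinimide, O=C1CCC(=O)N1I
Why: Electrophilic aromatic iodination should go to the ring carbon between OH and OBn (ortho to the chelated phenol) rather than to the more crowded carbon between the two benzyloxy groups, which is the regiochemistry known for 2-hydroxy-4,6-dialkoxyaryl carbonyl compounds.

**Step 3**
Reactants: 3 4,6-bis(benzyloxy)-2-hydroxy-3-iodobenzaldehyde; 4 4-(benzyloxy)phenylmagnesium bromide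
Product: 5 3,5-bis(benzyloxy)-2-{[4-(benzyloxy)phenyl](hydroxy)methyl}-6-iodophenol (racemic at the carbinol carbon)
Conditions: 4 (2.3 equiv), THF, −20 to 0 °C; pH 7 buffer work-up; used crude
Reagents that add atoms: none
Why: Grignard addition in which the first equivalent deprotonates the phenol and the second adds to the aldehyde, while iodine–magnesium exchange by an arylmagnesium bromide is slow on this electron-rich phenoxide at 0 °C; the new carbinol centre is racemic and is erased in step 4.

**Step 4**
Reactants: 5 3,5-bis(benzyloxy)-2-{[4-(benzyloxy)phenyl](hydroxy)methyl}-6-iodophenol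
Product: 6 3,5-bis(benzyloxy)-2-[4-(benzyloxy)benzyl]-6-iodophenol
Conditions: Et3SiH (3 equiv), TFA (2 equiv), CH2Cl2, −40 to 0 °C
Reagents that add atoms: none
Why: Ionic hydrogenation, in which the doubly activated benzhydrol ionises with little acid at low temperature to an ortho-quinone-methide-like cation that the silane reduces to the diarylmethane, under conditions mild enough to avoid protodeiodination and to keep the benzyl ethers.

**Step 5**
Reactants: 7 4-(benzyloxy)benzaldehyde; 8 (triphenylphosphoranylidene)acetaldehyde
Product: 9 (E)-3-[4-(benzyloxy)phenyl]prop-2-enal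
Conditions: 8 (1.0 equiv), toluene, 80 °C
Reagents that add atoms: none
Why: Wittig olefination with the stabilised formylmethylene ylide should give the E-enal, and the use of one equivalent of ylide limits a second homologation.

**Step 6**
Reactants: 9 (E)-3-[4-(benzyloxy)phenyl]prop-2-enal
Product: 10 (2R,3S)-3-[4-(benzyloxy)phenyl]oxirane-2-carbaldehyde (trans)
Conditions: (R)-2-{bis[3,5-bis(trifluoromethyl)phenyl](trimethylsilyloxy)methyl}pyrrolidine (10 mol %), 35% aq H2O2 (1.3 equiv), CH2Cl2, rt; filtration through Et3N-deactivated silica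
Reagents that add atoms: hydrogen peroxide, OO
Why: Iminium-catalysed epoxidation of the Weitz–Scheffer type, in which hydrogen peroxide adds to Cβ of the E,s-trans iminium ion on the face left open by the bulky diaryl(silyloxy)methyl group of the (R)-catalyst and the resulting enamine closes onto the O–O bond, which should set both centres as the trans-(2R,3S) epoxide.

**Step 7**
Reactants: 10 (2R,3S)-3-[4-(benzyloxy)phenyl]oxirane-2-carbaldehyde
Product: 11 methyl (2R,3S)-3-[4-(benzyloxy)phenyl]oxirane-2-carboxylate
Conditions: I2 (1.3 equiv), KOH (2.6 equiv), MeOH, 0 °C; recrystallisation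
Reagents that add atoms: methanol, CO
Why: Oxidative esterification through the hypoiodite of the methyl hemiacetal runs in base, which suits the acid-labile para-alkoxyphenyl epoxide (glycidic esters survive the methoxide medium of the Darzens reaction), touches neither stereocentre, and should give a crystalline ester from which minor isomers can be removed.

**Step 8**
Reactants: 11 methyl (2R,3S)-3-[4-(benzyloxy)phenyl]oxirane-2-carboxylate
Product: 12 potassium (2R,3S)-3-[4-(benzyloxy)phenyl]oxirane-2-carboxylate
Conditions: KOH (1.0 equiv), EtOH, 0 °C; salt filtered off and dried in vacuo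
Reagents that add atoms: potassium hydroxide, [K+].[OH-]
Why: Saponification with one equivalent of KOH should precipitate the potassium glycidate, so that the free acid, which would lose CO2 with opening of the epoxide, is never formed and no bond to a stereocentre is touched.

**Step 9**
Reactants: 12 potassium (2R,3S)-3-[4-(benzyloxy)phenyl]oxirane-2-carboxylate; 6 3,5-bis(benzyloxy)-2-[4-(benzyloxy)benzyl]-6-iodophenol
Product: 14 3,5-bis(benzyloxy)-2-[4-(benzyloxy)benzyl]-6-iodophenyl (2R,3S)-3-[4-(benzyloxy)phenyl]oxirane-2-carboxylate, via mixed pivalic anhydride 13 (not isolated)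
Conditions: PivCl (1.05 equiv), THF, −10 °C; then 6, Et3N (1.2 equiv), DMAP (0.2 equiv), −10 °C to rt; Et3N-deactivated silica
Reagents that add atoms: pivaloyl chloride, CC(C)(C)C(=O)Cl (its atoms stand in 13 only)
Why: Mixed-anhydride esterification with DMAP catalysis, in which the carboxylate salt reacts with pivaloyl chloride without release of acid and the hindered phenol is acylated at the less crowded and more electrophilic glycidoyl carbonyl, both stereocentres staying untouched.

**Step 10**
Reactants: 14 3,5-bis(benzyloxy)-2-[4-(benzyloxy)benzyl]-6-iodophenyl (2R,3S)-3-[4-(benzyloxy)phenyl]oxirane-2-carboxylate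
Product: 17 (2R,3R)-5,7-bis(benzyloxy)-8-[4-(benzyloxy)benzyl]-2-[4-(benzyloxy)phenyl]-3-hydroxychroman-4-one, via aryllithium 15 (not isolated), via lithium phenoxide 16 (not isolated)
Conditions: n-BuLi (1.05 equiv), THF (0.01 M), −100 °C, 10 min; then MsOH (1.2 equiv), −100 to 0 °C
Reagents that add atoms: none
Why: Proposed new method: iodine–lithium exchange at the carbon flanked by the acyloxy and a benzyloxy group should be faster at −100 °C than addition of n-BuLi to the ester and gives aryllithium 15, which attacks its own ester carbonyl and collapses with a 1,3 O-to-C acyl shift (anionic ortho-Fries rearrangement, the closest known type being the halogen–metal-exchange-induced shift of 2-haloaryl esters, not yet shown on a glycidate or coupled to a ring closure), so that C4–C4a is made and O1 is released as lithium phenoxide 16. Protonation with MsOH while still cold shuts off the 5-exo attack of the phenoxide on Cα (the aurone-type path of 6'-alkoxy-2'-hydroxychalcone epoxides in base), and the small excess of acid then lets the phenol open the epoxide at the para-alkoxybenzylic Cβ, a 6-endo-tet closure of ring C that is the known acid-mode cyclisation of 2'-hydroxychalcone epoxides to dihydroflavonols. C3 keeps the Cα–O bond of the epoxide and therefore the R configuration set in step 6. C2 is formed by backside attack of O1 (S in 14 becomes R), and any leakage through the benzylic cation should end in the same 2,3-trans isomer because closure with aryl and hydroxyl both equatorial is favoured, so the control element is the epoxide backed by C3. The selectivity needed (8-benzyl and not 6-benzyl, chromanone and not 4-aryldihydrocoumarin) is secured because iodine marks the only carbon that can take the acyl group, the only free oxygen is the one the acyl group has left, and the benzylic carbon stays inert until the carbon nucleophile has been used up. High dilution and the non-nucleophilic mesylate counter-ion guard against intermolecular acyl transfer and halohydrin formation.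

**Step 11**
Reactants: 17 (2R,3R)-5,7-bis(benzyloxy)-8-[4-(benzyloxy)benzyl]-2-[4-(benzyloxy)phenyl]-3-hydroxychroman-4-one
Product: 18 (2R,3R)-3,5,7-trihydroxy-8-(4-hydroxybenzyl)-2-(4-hydroxyphenyl)chroman-4-one
Conditions: H2 (1 atm), 10% Pd/C, THF–MeOH, rt, stopped at full debenzylation
Reagents that add atoms: none
Why: Catalytic hydrogenolysis of the four benzyl ethers under neutral conditions, as is usual for benzylated dihydroflavonols, should leave the ketone, the cyclic benzylic C2–O1 bond, the diarylmethane and both stereocentres intact.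

**Compound list**
1 | 2,4,6-trihydroxybenzaldehyde | O=Cc1c(O)cc(O)cc1O | starting material
2 | 2,4-bis(benzyloxy)-6-hydroxybenzaldehyde | O=Cc1c(O)cc(OCc2ccccc2)cc1OCc1ccccc1 | intermediate
3 | 4,6-bis(benzyloxy)-2-hydroxy-3-iodobenzaldehyde | O=Cc1c(O)c(I)c(OCc2ccccc2)cc1OCc1ccccc1 | intermediate
4 | 4-(benzyloxy)phenylmagnesium bromide | Br[Mg]c1ccc(OCc2ccccc2)cc1 | starting material
5 | 3,5-bis(benzyloxy)-2-{[4-(benzyloxy)phenyl](hydroxy)methyl}-6-iodophenol, racemic carbinol | OC(c1ccc(OCc2ccccc2)cc1)c1c(O)c(I)c(OCc2ccccc2)cc1OCc1ccccc1 | intermediate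
6 | 3,5-bis(benzyloxy)-2-[4-(benzyloxy)benzyl]-6-iodophenol | Oc1c(I)c(OCc2ccccc2)cc(OCc2ccccc2)c1Cc1ccc(OCc2ccccc2)cc1 | intermediate
7 | 4-(benzyloxy)benzaldehyde | O=Cc1ccc(OCc2ccccc2)cc1 | starting material
8 | (triphenylphosphoranylidene)acetaldehyde | O=CC=P(c1ccccc1)(c1ccccc1)c1ccccc1 | starting material
9 | (E)-3-[4-(benzyloxy)phenyl]prop-2-enal | O=C/C=C/c1ccc(OCc2ccccc2)cc1 | intermediate
10 | (2R,3S)-3-[4-(benzyloxy)phenyl]oxirane-2-carbaldehyde | c1ccccc1COc2ccc(cc2)[C@H]3[C@@H](O3)C=O | intermediate
11 | methyl (2R,3S)-3-[4-(benzyloxy)phenyl]oxirane-2-carboxylate | c1ccccc1COc2ccc(cc2)[C@H]3[C@@H](O3)C(=O)OC | intermediate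
12 | potassium (2R,3S)-3-[4-(benzyloxy)phenyl]oxirane-2-carboxylate | c1ccccc1COc2ccc(cc2)[C@H]3[C@@H](O3)C(=O)[O-].[K+] | intermediate
13 | (2R,3S)-3-[4-(benzyloxy)phenyl]oxirane-2-carboxylic pivalic anhydride | c1ccccc1COc2ccc(cc2)[C@H]3[C@@H](O3)C(=O)OC(=O)C(C)(C)C | intermediate
14 | 3,5-bis(benzyloxy)-2-[4-(benzyloxy)benzyl]-6-iodophenyl (2R,3S)-3-[4-(benzyloxy)phenyl]oxirane-2-carboxylate | c1ccccc1COc2ccc(cc2)[C@H]3[C@@H](O3)C(=O)Oc4c(I)c(OCc5ccccc5)cc(OCc5ccccc5)c4Cc6ccc(OCc7ccccc7)cc6 | intermediate
15 | 6-lithio analogue of 14 (lithium in place of iodine) | c1ccccc1COc2ccc(cc2)[C@H]3[C@@H](O3)C(=O)Oc4c([Li])c(OCc5ccccc5)cc(OCc5ccccc5)c4Cc6ccc(OCc7ccccc7)cc6 | intermediate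
16 | lithium 3,5-bis(benzyloxy)-2-[4-(benzyloxy)benzyl]-6-{[(2R,3S)-3-[4-(benzyloxy)phenyl]oxiran-2-yl]carbonyl}phenolate | c1ccccc1COc2ccc(cc2)[C@H]3[C@@H](O3)C(=O)c4c([O-])c(Cc5ccc(OCc6ccccc6)cc5)c(OCc5ccccc5)cc4OCc5ccccc5.[Li+] | intermediate
17 | (2R,3R)-5,7-bis(benzyloxy)-8-[4-(benzyloxy)benzyl]-2-[4-(benzyloxy)phenyl]-3-hydroxychroman-4-one | O=C1c2c(OCc3ccccc3)cc(OCc3ccccc3)c(Cc3ccc(OCc4ccccc4)cc3)c2O[C@H](c2ccc(OCc3ccccc3)cc2)[C@H]1O | intermediate
18 | (2R,3R)-3,5,7-trihydroxy-8-(4-hydroxybenzyl)-2-(4-hydroxyphenyl)chroman-4-one | O=C1c2c(O)cc(O)c(Cc3ccc(O)cc3)c2O[C@H](c2ccc(O)cc2)[C@H]1O | target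

Total step count: 11. Longest linear sequence: 7 steps (steps 1–4, 9, 10, 11; the branch through steps 5–8 is equally long).

**Steps most likely to fail**

1. Step 10. Addition of n-BuLi to the activated aryl ester, intermolecular acyl transfer, or ring closure at Cα instead of Cβ may compete.
   - The fallback uses known chemistry. It sets out from 6 and 10 and comes back at 17.
   - Phenol 6 is capped with MOMCl and i-Pr2NEt to give the methoxymethyl ether F1.
   - Iodine–lithium exchange (n-BuLi, THF, −78 °C) and addition to epoxy aldehyde 10 give the epoxy carbinol F2, as a mixture of epimers at the new carbinol carbon.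
   - Dess–Martin oxidation gives the 2'-O-methoxymethyl epoxy ketone F3.
   - HCl in MeOH–THF removes the acetal, and the freed phenol closes ring C at Cβ to give 17.

2. Step 9. Decarboxylative opening of the glycidate during activation, or acyl transfer from the wrong carbonyl of the anhydride to the crowded phenol, may spoil the esterification.
   - The fallback gives up the ester tether. It sets out from 6 and 11 and comes back at 16.
   - Phenol 6 is treated with n-BuLi (2.1 equiv, THF, −78 °C) to give the O,C-dilithio species F4.
   - F4 is acylated at carbon by methyl ester 11 in an intermolecular reaction and gives lithium phenoxide 16.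
   - The MsOH quench of step 10 then leads to 17. Steps 8 and 9 drop out.

3. Step 6. Slow iminium formation from the electron-rich enal, erosion of trans selectivity in the ring-closing event, or acid-induced opening of the epoxide during isolation may occur.
   - The fallback replaces catalysis by resolution. It sets out from 7 and comes back at 11.
   - Darzens condensation of 7 with methyl chloroacetate (NaOMe, MeOH, −10 °C to rt) gives the racemic trans-glycidate F5.
   - Enantioselective hydrolysis with Serratia marcescens lipase (toluene, pH 8 buffer), as practised on the 4-methoxy congener, consumes the (2S,3R)-ester and leaves 11. Steps 5 to 7 drop out.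

**Further compounds**
F1 | step 10 | 1,5-bis(benzyloxy)-2-[4-(benzyloxy)benzyl]-4-iodo-3-(methoxymethoxy)benzene | COCOc1c(I)c(OCc2ccccc2)cc(OCc2ccccc2)c1Cc1ccc(OCc2ccccc2)cc1
F2 | step 10 | {4,6-bis(benzyloxy)-3-[4-(benzyloxy)benzyl]-2-(methoxymethoxy)phenyl}{(2S,3S)-3-[4-(benzyloxy)phenyl]oxiran-2-yl}methanol, epimers at the carbinol carbon | c1ccccc1COc2ccc(cc2)[C@H]3[C@@H](O3)C(O)c4c(OCOC)c(Cc5ccc(OCc6ccccc6)cc5)c(OCc5ccccc5)cc4OCc5ccccc5
F3 | step 10 | {4,6-bis(benzyloxy)-3-[4-(benzyloxy)benzyl]-2-(methoxymethoxy)phenyl}{(2R,3S)-3-[4-(benzyloxy)phenyl]oxiran-2-yl}methanone | c1ccccc1COc2ccc(cc2)[C@H]3[C@@H](O3)C(=O)c4c(OCOC)c(Cc5ccc(OCc6ccccc6)cc5)c(OCc5ccccc5)cc4OCc5ccccc5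
F4 | step 9 | lithium 3,5-bis(benzyloxy)-2-[4-(benzyloxy)benzyl]-6-lithiophenolate | [Li+].[O-]c1c([Li])c(OCc2ccccc2)cc(OCc2ccccc2)c1Cc1ccc(OCc2ccccc2)cc1
F5 | step 6 | methyl trans-3-[4-(benzyloxy)phenyl]oxirane-2-carboxylate, racemate (both enantiomers written) | c1ccccc1COc2ccc(cc2)[C@H]3[C@@H](O3)C(=O)OC.c1ccccc1COc2ccc(cc2)[C@@H]3[C@H](O3)C(=O)OC
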